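In a one-step world where starting material meets reagent at fixed equivalents, the fraction converted per hour scales with the charged concentration, so a flask at half the charge needs twice the time for any stage.

| flask | starting material | reagent | remark | time |
|---|---|---|---|---|
| alpha | 0.26 M | 3 equiv | run made earlier |  |
| flask | 0.13 M | 3.00 equiv |  | 12 h |

- alpha (time / h: bis adduct / %, starting material / %): 0.500: 4.0, 66.0; 1.00: 10.8, 44.2; 1.50: 15.1, 30.1; 2.00: 19.8, 21.7; 2.50: 20.9, 14.1; 3.00: 19.7, 11.9; 4.00: 18.0, 6.3

(scatter of a reading: 1 percentage point)

- the moment within 12 h at which there is most bis adduct
- the amount of bis adduct, in percent of the starting material charged, at that time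

- the earlier runs were read with a standard deviation of 1 percentage point

I therefore carried one quantity from the alpha run: the exposure, the charged concentration of starting material times the time. Its highest bis adduct reading, 20.9% at 2.50 h, put the peak at an exposure of 39.0 M·min. Since the equivalents were the same, dividing by 0.13 M gave 5.00 h for the flask, provided every step, the loss of bis adduct included, needed two partners, which I assumed.

My second way used starting material. Its first alpha reading gave a pseudo-first-order rate of 0.831 h⁻¹; halved, this reckoned the flask down to the 14.1% of that highest reading in 4.71 h. The two ways parted by 0.290 h, and the clock was the one that cheated: late in alpha the rate read 0.636 h⁻¹, slower than the early one, so a clock holding the early rate arrived sooner. Exposure carries that slowing over from the run itself. I committed to 5.00 h, with a height near the alpha reading.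

The forecast differed, leaning towards “unimolecular decomposition, which keeps its rate” and giving 14% at 4.6 h.

The flask gave 19.9% at 5.49 h, later than my time. Its exposure was 1.10 times mine, and it corresponded to 2.74 h in alpha, later than the reading at 2.50 h and earlier than the one at 3.00 h.

    reagent + bis adduct → tris adduct + by-product (k = 0.550 M⁻¹ h⁻¹)
    bis adduct + by-product → side product B (k = 0.690 M⁻¹ h⁻¹)
    reagent + tris adduct → tetra adduct + by-product (k = 0.150 M⁻¹ h⁻¹)
    reagent + first product → bis adduct + by-product (k = 1.10 M⁻¹ h⁻¹)
    starting material + first product → side product A (k = 3.00 M⁻¹ h⁻¹)
    starting material + reagent → first product + by-product (k = 0.960 M⁻¹ h⁻¹)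

In the flask, starting material + reagent had half of its turnover up to 12 h behind it by 1.52 h, when bis adduct, each step taken net, was made 4.66 times faster than it was used. Reagent + bis adduct reached the halfway mark of its own turnover at 5.85 h, close to the peak.

With 0.033 M of starting material and the same equivalents, the exposure put the peak at 19.7 h, beyond 12 h. Its end then corresponded to 1.52 h in alpha, beside the reading of 15.1% at 1.50 h. The computed neighbour gave 16.1% as its most bis adduct, and 16.1% stood at 12.0 h.

The numbers in the tables come from a simulation with constants of no real substance, noise included.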